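## The problem

- Target 12 is a flavone (rings A and C form a 4H-chromen-4-one). It carries an isovanilloid ring B (3'-OH, 4'-OMe) at C2 and a 4-hydroxybenzyl group at C8. It has no stereocentre, so nothing needs control in three dimensions.
- The difficulty lies in ring A. Five of its six positions are substituted (C4a acyl, C5 OH, C7 OH, C8 arylmethyl, C8a O1), and only C6 bears hydrogen.
- C6 and C8 each lie between two oxygen-bearing carbons and differ little in nucleophilicity. A 2,4,6-trihydroxyphenyl ketone can also close ring C through either ortho hydroxyl. Late benzylation and late pyranone closure are therefore both open to the 6-benzyl isomer, and hot acid can interconvert the two series by ring opening (Wessely–Moser rearrangement).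
- Four phenols must end free next to one methyl ether, so no unselective demethylation is allowed. Once unmasked, ring A, the guaiacol-type ring B and the p-hydroxybenzyl group (a latent p-quinone methide) tolerate neither oxidants nor hot strong acid.
- The feature that opens the plan is a hidden chain. The atoms C2–C3–C4–C4a–C8a–C8–CH2 form an unbranched seven-carbon chain between the two outer aryl rings, oxygenated at C2, C4 and C8a. This is a 1,7-diarylheptane-1,3,5-trione closed through O1 to a 4-pyranone (ring C).
- The three remaining atoms of ring A, C5–C6–C7, are a malonyl unit that spans C4a and C8. These two carbons are the α- and γ-carbons of the dienolate of that 2-alkyl-4-pyranone.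
- Ring A can therefore be laid onto an intact ring C. The carbon that bears the arylmethyl group is bonded to C8a before ring A exists.

## Retrosynthesis

**12 ⇒ 11.** The two O–CH2Ph bonds of bis(benzyl ether) 11 are cut.
- Only the two phenols that exist before the key step (3'-OH and the benzyl-ring OH) need a mask. The 5- and 7-hydroxyls are born free in the key step.
- Benzyl is preferred to acetal or silyl groups because it must pass amide base, NaH at reflux, sulfonic acid, silyl triflate and an acid chloride.
- The forward reaction must spare 4'-OMe, the diarylmethane CH2 and the C2=C3 bond.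

**11 ⇒ 7 + 8.** The bonds C4a–C5 and C7–C8 are cut, which removes C5–C6–C7 as malonyl dichloride 8 and leaves pyranone 7.
- The neighbouring cuts reopen the 6/8 question: C8–CH2 on the finished flavone, or O1–C8a and C4–C4a on a phloroglucinol. This cut does not, because C8 stays bonded to C8a throughout.
- The pentasubstituted benzene disappears completely. Compound 7 is a monocyclic pyranone with one enolisable position.
- The forward reaction must make the C8/C4a pair act as a C,C- and not a C,O-dinucleophile. Because 8 is symmetric, either order of bond formation gives the same product.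

**7 ⇒ 6.** The O1–C8a bond (equivalently O1–C2) is cut to give the open triketone 6. Only one 4-pyranone can form from a linear 1,3,5-triketone, so the forward cyclodehydration has no regiochemical choice. It only has to spare the benzyl ethers.

**6 ⇒ 3 + 5.** The C2–C3 bond is cut, giving β-diketone 3 and the non-enolisable ester 5.
- Cutting C4–C4a instead would need an aroylacetone and a 3-arylpropanoate, and the latter can self-condense.
- The forward Claisen aroylation must take place at the CH3 terminus of 3 and not at its CH2 terminus.

**3 ⇒ 1 + 2, and 5 ⇒ 4.** The C8–CH2 bond, the crux of every other plan, is made first.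
- It forms by SN2 alkylation of the dianion of pentane-2,4-dione 1 with benzylic chloride 2, at a stage where the two methyl groups are equivalent.
- Compound 1 then supplies C8, C8a, C4a, C4 and C3, and each of its three nucleophilic carbons is used.
- Ester 5 comes from methyl isovanillate 4 by O-benzylation, so the 3'-OH/4'-OMe pattern is bought and not made.

## Roads not taken

**Alternative 1:** (the most obvious) cut O1–C2 and C2–C3.
- Forward key step: acetophenone A1 is O-aroylated with acid chloride A2, rearranged (Baker–Venkataraman) and cyclodehydrated.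
- The difficulty moves into A1. It requires C-monobenzylation of an unprotected triphenolic ketone, in competition with O-alkylation and double C-alkylation.
- Two of the three phenols must then be masked so that exactly the hydroxyl between acyl and benzyl stays free. The two chelated ortho hydroxyls differ only in one neighbour.
- Any loss of a mask before closure opens the way to the 6-benzyl isomer A3.
- The plan needs about twice as many steps, several of them protecting-group operations. In the chosen plan regiochemistry follows from connectivity.

**Alternative 2:** cut C8–CH2 on the finished flavone.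
- Forward key step: diosmetin A4 is combined with 4-hydroxybenzyl alcohol A5 under acid or heat, and p-quinone methide A6 is trapped in a biomimetic Friedel–Crafts reaction.
- Nothing in A4 separates C8 from C6 by more than a small electronic bias. The first product is more electron-rich than A4, so A3 and the 6,8-bis adduct A7 are built-in companions of 12.
- The isomers differ only in the position of one substituent.
- The precursor is also nearly as complex as the product, so the key step solves little.
- The halogenation/cross-coupling variant of this cut buys regiocontrol with full protection. It is kept as the fallback for step 5.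

**Alternative 3:** cut C4–C4a and O1–C2.
- Forward key step: the symmetric 2-(4-hydroxybenzyl)phloroglucinol A8 is condensed thermally with β-keto ester A9 (Mentzer-type pyrone synthesis).
- The symmetry of A8 makes the C-acylation unambiguous.
- The following O-closure must choose between the hydroxyl next to the benzyl group (giving 12) and the unhindered one (giving A3). Sterics favour the wrong one.
- Temperatures above 200 °C with a free p-hydroxybenzylphenol invite retro-Friedel–Crafts loss of A6 and scrambling.
- A8 itself needs a monobenzylation of a symmetric triphenol.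
- The chosen plan makes O1–C8a before ring A exists and so removes this choice.

Key step: step 5

Remark on stereochemistry: the SMILES of 12 carries no stereodescriptor, and the structure has no stereocentre, stereogenic axis or stereogenic double bond. The compound is achiral, so the demand for a single enantiomer is met by the constitution alone.

## Route

Step 1
Reactants: 1 pentane-2,4-dione; 2 4-(benzyloxy)benzyl chloride
Product: 3 6-[4-(benzyloxy)phenyl]hexane-2,4-dione
Conditions: LDA (2.1 equiv), THF, 0 °C; then 2 (0.95 equiv), 0 °C → rt; 1 M HCl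
Reagents that add atoms: none
Why: γ-Alkylation of a β-diketone dianion; the terminal carbanion is by far the more nucleophilic site, so SN2 on the benzylic chloride should occur at CH3 and not at C3. The two methyl groups of 1 are equivalent, and a slight deficit of 2 limits double alkylation.

Step 2
Reactants: 4 methyl 3-hydroxy-4-methoxybenzoate
Product: 5 methyl 3-(benzyloxy)-4-methoxybenzoate
Conditions: BnBr (1.1 equiv), K2CO3 (1.5 equiv), DMF, 60 °C
Reagents that add atoms: benzyl bromide, BrCc1ccccc1
Why: Williamson etherification of the only phenol; the ester and the methyl ether are inert to carbonate.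

Step 3
Reactants: 3 6-[4-(benzyloxy)phenyl]hexane-2,4-dione; 5 methyl 3-(benzyloxy)-4-methoxybenzoate
Product: 6 1-[3-(benzyloxy)-4-methoxyphenyl]-7-[4-(benzyloxy)phenyl]heptane-1,3,5-trione
Conditions: NaH (4 equiv), DME, reflux; then cold 1 M HCl
Reagents that add atoms: none
Why: Claisen aroylation of a β-diketone at its terminal carbon with excess NaH, driven by formation of the triketone dianion. The CH3 terminus is less hindered and kinetically more acidic than the CH2 terminus, and 5 cannot enolise or self-condense.

Step 4
Reactants: 6 1-[3-(benzyloxy)-4-methoxyphenyl]-7-[4-(benzyloxy)phenyl]heptane-1,3,5-trione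
Product: 7 2-[3-(benzyloxy)-4-methoxyphenyl]-6-{2-[4-(benzyloxy)phenyl]ethyl}-4H-pyran-4-one
Conditions: p-TsOH·H2O (10 mol %), toluene, reflux, Dean–Stark
Reagents that add atoms: none
Why: Acid-catalysed cyclodehydration of a 1,3,5-triketone to a 2,6-disubstituted 4-pyranone (6-exo-trig attack of a terminal enol oxygen on the other terminal carbonyl, then loss of water); both directions of closure give the same 7. Catalytic sulfonic acid with azeotropic removal of water should leave the aryl benzyl ethers intact.

Step 5
Reactants: 7 2-[3-(benzyloxy)-4-methoxyphenyl]-6-{2-[4-(benzyloxy)phenyl]ethyl}-4H-pyran-4-one; 8 malonyl dichloride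
Product: 11 2-[3-(benzyloxy)-4-methoxyphenyl]-8-[4-(benzyloxy)benzyl]-5,7-dihydroxy-4H-chromen-4-one, via 4-silyloxy-2-alkylidene-2H-pyran 9 (not isolated), via β-keto acid chloride 10 (not isolated)
Conditions: TBSOTf (1.1 equiv), i-Pr2NEt (1.05 equiv), CH2Cl2, 0 °C; slow cannulation into 8 (1.05 equiv), CH2Cl2, −78 °C → rt; then ClCH2CH2Cl, 60 °C; MeOH quench
Reagents that add atoms: tert-butyldimethylsilyl trifluoromethanesulfonate, CC(C)(C)[Si](C)(C)OS(=O)(=O)C(F)(F)F (its silyl group is present in 9 only and is lost again before 11)
Why: Proposed new method: O-silylation of the pyranone carbonyl gives a 4-silyloxypyrylium ion whose only acidic C–H bonds (C8–H2) are cleared by the amine, so 9, a pyrylium anhydrobase that is at the same time a cross-conjugated silyl dienol ether, is the only enol derivative that can form. Its exocyclic carbon C8 is the one site whose attack on an acyl chloride of 8 regenerates the aromatic pyrylium (vinylogous Mukaiyama-type acylation, bond C7–C8); chloride then takes the silyl group and leaves pyranone 10. In 10 the C8–H is doubly activated, and enolisation with loss of HCl gives the dienylketene O=C5=C6H–C7(OH)=C8–C8a=C4a, which closes ring A by forming C4a–C5, as a 6π electrocyclisation or, in polar terms, as a 6-(enolexo)-exo-trig C-acylation of C4a; tautomerisation to the 5,7-diol makes the closure irreversible. The closest known reaction types are the C-acylation of methylenepyrans and silyl dienol ethers with acid chlorides, the cyclocondensation of malonyl dichloride or activated malonates with 1,3-dinucleophiles, the last stage of the Danheiser benzannulation and the Claisen-type folding of polyketide chains to acylphloroglucinols; new is the use of the α,γ-carbon pair of a 4-pyranone as the C,C-dinucleophile. No stereocentre is set: C8 of 10 is stereogenic but labile and ends sp2. Of the two selectivities needed, C,C against C,O annulation is secured by the silyl cap on O4 during the first acylation and by the base-free second stage, in which acylation of the pyranone oxygen stays reversible while aromatisation is not. 8-Benzyl against 6-benzyl is fixed by connectivity, since C8 carries the arylmethyl group and is bonded to C8a before ring A exists and O1 is never released; a first attack through C4a would lead to the same 11 because 8 is symmetric. Slow inverse addition keeps 8 in local excess and holds back 2:1 adducts.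

Step 6
Reactants: 11 2-[3-(benzyloxy)-4-methoxyphenyl]-8-[4-(benzyloxy)benzyl]-5,7-dihydroxy-4H-chromen-4-one
Product: 12 5,7-dihydroxy-2-(3-hydroxy-4-methoxyphenyl)-8-(4-hydroxybenzyl)-4H-chromen-4-one (CNP0159308.0)
Conditions: H2 (1 atm), 10% Pd/C, THF–MeOH, rt, stopped after uptake of 2 equiv
Reagents that add atoms: none
Why: Hydrogenolysis of two aryl benzyl ethers under neutral conditions. The methyl ether, the diarylmethane CH2 and the conjugated C2=C3 bond of the flavone should persist at 1 atm.

## Compound list

1 | pentane-2,4-dione | CC(=O)CC(C)=O | starting material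
2 | 4-(benzyloxy)benzyl chloride | ClCc1ccc(OCc2ccccc2)cc1 | starting material
3 | 6-[4-(benzyloxy)phenyl]hexane-2,4-dione | CC(=O)CC(=O)CCc1ccc(OCc2ccccc2)cc1 | intermediate
4 | methyl 3-hydroxy-4-methoxybenzoate (methyl isovanillate) | COC(=O)c1ccc(OC)c(O)c1 | starting material
5 | methyl 3-(benzyloxy)-4-methoxybenzoate | COC(=O)c1ccc(OC)c(OCc2ccccc2)c1 | intermediate
6 | 1-[3-(benzyloxy)-4-methoxyphenyl]-7-[4-(benzyloxy)phenyl]heptane-1,3,5-trione (drawn as the triketo tautomer) | COc1ccc(C(=O)CC(=O)CC(=O)CCc2ccc(OCc3ccccc3)cc2)cc1OCc1ccccc1 | intermediate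
7 | 2-[3-(benzyloxy)-4-methoxyphenyl]-6-{2-[4-(benzyloxy)phenyl]ethyl}-4H-pyran-4-one | COc1ccc(-c2cc(=O)cc(CCc3ccc(OCc4ccccc4)cc3)o2)cc1OCc1ccccc1 | intermediate
8 | malonyl dichloride (propanedioyl dichloride) | O=C(Cl)CC(=O)Cl | starting material
9 | tert-butyl({6-[3-(benzyloxy)-4-methoxyphenyl]-2-{2-[4-(benzyloxy)phenyl]ethylidene}-2H-pyran-4-yl}oxy)dimethylsilane (E/Z at the exocyclic alkene of no consequence) | COc1ccc(C2=CC(O[Si](C)(C)C(C)(C)C)=CC(=CCc3ccc(OCc4ccccc4)cc3)O2)cc1OCc1ccccc1 | intermediate
10 | 4-{6-[3-(benzyloxy)-4-methoxyphenyl]-4-oxo-4H-pyran-2-yl}-5-[4-(benzyloxy)phenyl]-3-oxopentanoyl chloride (racemic, configurationally labile) | COc1ccc(-c2cc(=O)cc(C(Cc3ccc(OCc4ccccc4)cc3)C(=O)CC(=O)Cl)o2)cc1OCc1ccccc1 | intermediate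
11 | 2-[3-(benzyloxy)-4-methoxyphenyl]-8-[4-(benzyloxy)benzyl]-5,7-dihydroxy-4H-chromen-4-one | COc1ccc(-c2cc(=O)c3c(O)cc(O)c(Cc4ccc(OCc5ccccc5)cc4)c3o2)cc1OCc1ccccc1 | intermediate
12 | 5,7-dihydroxy-2-(3-hydroxy-4-methoxyphenyl)-8-(4-hydroxybenzyl)-4H-chromen-4-one (achiral) | COc1ccc(-c2cc(=O)c3c(O)cc(O)c(Cc4ccc(O)cc4)c3o2)cc1O | target

## Step count and least certain steps

Total steps: 6. Longest linear sequence: 5 (steps 1, 3, 4, 5, 6).

**Step 5 (key step, proposed new method).** Several processes can undermine it:
- Formation of the silyl dienol ether may be reversible or incomplete in the presence of the ammonium salt.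
- The acidic CH2 of 8 may transfer a proton to 9 instead of acylating it, which would return 7 and send 8 into ketene oligomerisation.
- Annulation may run through the pyranone oxygen instead of C4a.
- Two molecules of 9 may couple with one of 8.
- The acid chloride stage may be hydrolysed and decarboxylated before ring closure.

The fallback uses known chemistry. It sets out from 2 and comes back to the route at 12.
- Zinc insertion into 2 (Zn dust, LiCl, THF) gives 4-(benzyloxy)benzylzinc chloride F1.
- Commercial diosmetin A4 is perbenzylated (BnBr, K2CO3, DMF, 80 °C) to 5,7-bis(benzyloxy)-2-[3-(benzyloxy)-4-methoxyphenyl]-4H-chromen-4-one F2.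
- F2 is iodinated (NIS, cat. TFA, MeCN) at C8, the position less crowded than C6 between two benzyloxy groups. This gives the 8-iodoflavone F3.
- Negishi coupling of F1 with F3 (Pd(OAc)2, SPhos, THF) gives the tetrabenzyl ether F4.
- Hydrogenolysis of F4 gives 12.

**Step 3.** Deprotonation and aroylation may occur at the CH2 terminus of 3 instead of the CH3 terminus. A second aroylation, or an aldol-type carbocyclisation of the triketone anion onto the aryl ketone, may also consume material.

The fallback reverses the order of the two C–C bond formations so that only equivalent methyl groups are offered to the ester. It sets out from 5 (with 1) and comes back at 7.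
- Aroylation of 1 with 5 (NaH, DME, reflux) gives 1-[3-(benzyloxy)-4-methoxyphenyl]hexane-1,3,5-trione F5.
- Cyclodehydration as in step 4 gives 2-[3-(benzyloxy)-4-methoxyphenyl]-6-methyl-4H-pyran-4-one F6.
- γ-Deprotonation of F6 (LiHMDS, THF, −78 °C) and alkylation with 2 gives 7.

**Step 6.** The C2=C3 bond may be saturated. The reaction may also stall after the first benzyl group, as the polyphenol becomes poorly soluble and binds to the catalyst.

The fallback exchanges the protecting groups before the key step, so that the last step is a fluoride desilylation and no hydrogenation is used. It sets out from 7 and comes back at 12.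
- Acidolysis of 7 (TFA, pentamethylbenzene) at the robust pyranone stage gives 2-(3-hydroxy-4-methoxyphenyl)-6-[2-(4-hydroxyphenyl)ethyl]-4H-pyran-4-one F7.
- Silylation (TBSCl, imidazole, DMF) gives the bis(silyl ether) F8.
- The conditions of step 5 applied to F8 should give the bis-silylated flavone F9.
- TBAF buffered with AcOH releases 12 from F9.

**Step 1.** Proton exchange between the dianion and the monoanion of the product may lead to double alkylation, and some alkylation may occur at the central carbon.

The fallback builds the diketone from the ketone side. It sets out from 2 and comes back at 3.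
- Alkylation of ethyl acetoacetate with 2 (NaOEt, EtOH) gives ethyl 2-[4-(benzyloxy)benzyl]-3-oxobutanoate F10.
- Saponification and decarboxylation give 4-[4-(benzyloxy)phenyl]butan-2-one F11.
- Claisen condensation of F11 with ethyl acetate (NaH) at its methyl group gives 3.

## Further compounds

F1 | step 5 | 4-(benzyloxy)benzylzinc chloride | Cl[Zn]Cc1ccc(OCc2ccccc2)cc1
F2 | step 5 | 5,7-bis(benzyloxy)-2-[3-(benzyloxy)-4-methoxyphenyl]-4H-chromen-4-one | COc1ccc(-c2cc(=O)c3c(OCc4ccccc4)cc(OCc4ccccc4)cc3o2)cc1OCc1ccccc1
F3 | step 5 | 5,7-bis(benzyloxy)-2-[3-(benzyloxy)-4-methoxyphenyl]-8-iodo-4H-chromen-4-one | COc1ccc(-c2cc(=O)c3c(OCc4ccccc4)cc(OCc4ccccc4)c(I)c3o2)cc1OCc1ccccc1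
F4 | step 5 | 5,7-bis(benzyloxy)-8-[4-(benzyloxy)benzyl]-2-[3-(benzyloxy)-4-methoxyphenyl]-4H-chromen-4-one | COc1ccc(-c2cc(=O)c3c(OCc4ccccc4)cc(OCc4ccccc4)c(Cc4ccc(OCc5ccccc5)cc4)c3o2)cc1OCc1ccccc1
F5 | step 3 | 1-[3-(benzyloxy)-4-methoxyphenyl]hexane-1,3,5-trione | COc1ccc(C(=O)CC(=O)CC(C)=O)cc1OCc1ccccc1
F6 | step 3 | 2-[3-(benzyloxy)-4-methoxyphenyl]-6-methyl-4H-pyran-4-one | COc1ccc(-c2cc(=O)cc(C)o2)cc1OCc1ccccc1
F7 | step 6 | 2-(3-hydroxy-4-methoxyphenyl)-6-[2-(4-hydroxyphenyl)ethyl]-4H-pyran-4-one | COc1ccc(-c2cc(=O)cc(CCc3ccc(O)cc3)o2)cc1O
F8 | step 6 | 2-{3-[(tert-butyldimethylsilyl)oxy]-4-methoxyphenyl}-6-(2-{4-[(tert-butyldimethylsilyl)oxy]phenyl}ethyl)-4H-pyran-4-one | COc1ccc(-c2cc(=O)cc(CCc3ccc(O[Si](C)(C)C(C)(C)C)cc3)o2)cc1O[Si](C)(C)C(C)(C)C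
F9 | step 6 | 2-{3-[(tert-butyldimethylsilyl)oxy]-4-methoxyphenyl}-8-{4-[(tert-butyldimethylsilyl)oxy]benzyl}-5,7-dihydroxy-4H-chromen-4-one | COc1ccc(-c2cc(=O)c3c(O)cc(O)c(Cc4ccc(O[Si](C)(C)C(C)(C)C)cc4)c3o2)cc1O[Si](C)(C)C(C)(C)C
F10 | step 1 | ethyl 2-[4-(benzyloxy)benzyl]-3-oxobutanoate (racemic) | CCOC(=O)C(Cc1ccc(OCc2ccccc2)cc1)C(C)=O
F11 | step 1 | 4-[4-(benzyloxy)phenyl]butan-2-one | CC(=O)CCc1ccc(OCc2ccccc2)cc1
A1 | alternative 1 | 1-{3-[4-(benzyloxy)benzyl]-2-hydroxy-4,6-bis(methoxymethoxy)phenyl}ethanone | CC(=O)c1c(O)c(Cc2ccc(OCc3ccccc3)cc2)c(OCOC)cc1OCOC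
A2 | alternative 1 | 3-(benzyloxy)-4-methoxybenzoyl chloride | COc1ccc(C(=O)Cl)cc1OCc1ccccc1
A3 | alternative 1 | 5,7-dihydroxy-2-(3-hydroxy-4-methoxyphenyl)-6-(4-hydroxybenzyl)-4H-chromen-4-one | COc1ccc(-c2cc(=O)c3c(O)c(Cc4ccc(O)cc4)c(O)cc3o2)cc1O
A4 | alternative 2 | diosmetin, 5,7-dihydroxy-2-(3-hydroxy-4-methoxyphenyl)-4H-chromen-4-one | COc1ccc(-c2cc(=O)c3c(O)cc(O)cc3o2)cc1O
A5 | alternative 2 | 4-hydroxybenzyl alcohol | OCc1ccc(O)cc1
A6 | alternative 2 | 4-methylidenecyclohexa-2,5-dien-1-one (p-quinone methide) | C=C1C=CC(=O)C=C1
A7 | alternative 2 | 5,7-dihydroxy-2-(3-hydroxy-4-methoxyphenyl)-6,8-bis(4-hydroxybenzyl)-4H-chromen-4-one | COc1ccc(-c2cc(=O)c3c(O)c(Cc4ccc(O)cc4)c(O)c(Cc4ccc(O)cc4)c3o2)cc1O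
A8 | alternative 3 | 2-(4-hydroxybenzyl)benzene-1,3,5-triol | Oc1ccc(Cc2c(O)cc(O)cc2O)cc1
A9 | alternative 3 | ethyl 3-(3-hydroxy-4-methoxyphenyl)-3-oxopropanoate | CCOC(=O)CC(=O)c1ccc(OC)c(O)c1
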